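## Retrosynthetic overview

- Feature: ring D is a phloroglucinol whose oxygens on C5'', C7'' and C8a'' alternate with C4a'', C6'' and the ring B-bearing C8''. The pyrone must close through O1''/C4a'' next to ring B (8-aryl, not 6-aryl), which requires the three oxygens to be distinguishable.
- Ring C is cut last: six benzyl ethers (hydrogenolysis), then O1–C2 by an enantioselective oxa-Michael closure of an alkylidene β-ketoester, itself cut at the C2–C3 alkene into a ring B aldehyde and a ring A β-ketoester.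
- Ring E is cut at O1''–C2'' (6-endo closure of an o-hydroxyaryl ynone) and at C4''–C4a'' (ortho-formylation of the one free phenol, then a ring F acetylide).
- Ring D is cut into 3-ethoxycyclobut-2-en-1-one and a ring B aryl siloxyalkyne. A thermal benzannulation forms C8''–C8a'', C6''–C7'' and C4a''–C8a'' and delivers O1'' as free OH, O7'' as silyl ether and O5'' as ethyl ether.
- The siloxyalkyne comes from 3-bromo-4,5-dimethoxybenzaldehyde via dioxolane, methyl benzoate and a Kowalski ynolate. Rings form in the order B (bought), D, E (F bought), then C onto A (bought).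

Key step: step 4

Remark 1: the ring B–ring D axis has three ortho substituents; since the target carries no axial descriptor it is taken to rotate freely and is not controlled.
Remark 2: the sense of induction of the cinchona thiourea in step 15 is assumed; the quinidine-derived catalyst is written, and its quinine-derived pseudoenantiomer is used instead if a model closure gives the 2R series.
Remark 3: the catechol and ring F oxygens are carried as methyl ethers up to the flavone, because the 5''-O-ethyl group can only be removed by a Lewis acid that would strip benzyl ethers as well; benzyl ethers are installed afterwards for a neutral final deprotection.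

## Route

Step 1
Reactants: 1 3-bromo-4,5-dimethoxybenzaldehyde
Product: 2 2-(3-bromo-4,5-dimethoxyphenyl)-1,3-dioxolane
Conditions: ethylene glycol (3 equiv), p-TsOH·H2O (cat.), toluene, reflux, Dean–Stark
Reagents that add atoms: ethylene glycol, OCCO
Why: Acid-catalysed acetalisation with azeotropic removal of water masks the aldehyde (the later C2 of ring C) against the organolithium steps that follow.

Step 2
Reactants: 2 2-(3-bromo-4,5-dimethoxyphenyl)-1,3-dioxolane
Product: 4 methyl 5-(1,3-dioxolan-2-yl)-2,3-dimethoxybenzoate, via aryllithium 3 (not isolated)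
Conditions: n-BuLi (1.05 equiv), THF, −78 °C; cannulated into ClCO2Me (3 equiv), THF, −78 → 0 °C
Reagents that add atoms: methyl chloroformate, COC(=O)Cl
Why: Bromine–lithium exchange outpaces any attack on the acetal or methyl ethers at −78 °C, and inverse addition to excess chloroformate stops the acylation of the aryllithium at the ester.

Step 3
Reactants: 4 methyl 5-(1,3-dioxolan-2-yl)-2,3-dimethoxybenzoate
Product: 7 {[5-(1,3-dioxolan-2-yl)-2,3-dimethoxyphenyl]ethynyloxy}tri(propan-2-yl)silane (ring B aryl siloxyalkyne), via dibromoketone lithium enolate 5 (not isolated), via lithium ynolate 6 (not isolated)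
Conditions: CH2Br2 (2.2 equiv), lithium 2,2,6,6-tetramethylpiperidide (LiTMP, 2.1 equiv), THF, −78 °C; n-BuLi, −78 → 25 °C; TIPSOTf, −78 → 0 °C; aq. NaHCO3 work-up
Reagents that add atoms: dibromomethane, BrCBr; triisopropylsilyl trifluoromethanesulfonate, CC(C)[Si](OS(=O)(=O)C(F)(F)F)(C(C)C)C(C)C
Why: Kowalski ynolate formation: dibromomethyllithium adds to the ester, bromine–lithium exchange on enolate 5 triggers a 1,2-aryl shift of the carbenoid to ynolate 6, and the bulky silyl triflate traps it on oxygen; methyl ethers are inert to the excess alkyllithium.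

Step 4
Reactants: 7 ring B aryl siloxyalkyne; 8 3-ethoxycyclobut-2-en-1-one
Product: 13 2-[5-(1,3-dioxolan-2-yl)-2,3-dimethoxyphenyl]-5-ethoxy-3-(triisopropylsilyloxy)phenol, via ethoxy vinylketene 9 (not isolated), via 4-vinylcyclobutenone 10 (not isolated), via dienylketene 11 (not isolated), via cyclohexadienone 12 (not isolated)
Conditions: 8 (1.3 equiv, added slowly), toluene, 80 → 110 °C, argon
Reagents that add atoms: none
Why: Heating opens 8 by 4π electrocyclic cleavage to vinylketene 9, whose sp carbon is attacked by the nucleophilic aryl-bearing carbon of 7 in a regiospecific [2+2] cycloaddition to give 10; a second 4π opening gives dienylketene 11, 6π electrocyclisation gives dienone 12 and tautomerisation gives phenol 13. The closest known reaction is the thermal benzannulation of cyclobutenones with siloxyalkynes to monosilylated resorcinols (Danheiser benzannulation). Ring D is closed by the 6π electrocyclic closure that forms C4a''–C8a'', after the [2+2] step has formed C8''–C8a'' and C6''–C7''. No stereocentre is formed. The step needs regioselectivity in the ketene–alkyne union, and the oxygen-polarised alkyne secures it by placing ring B on C8'' between the silyl ether (O7'') and the free phenol (O1''), with the ethoxy group on C5''; it also needs phenol 13 to escape acylation by ketene 9, which the flanking aryl group and the slow addition of 8 should favour.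

Step 5
Reactants: 13 2-aryl-5-ethoxy-3-(triisopropylsilyloxy)phenol
Product: 14 3-[5-(1,3-dioxolan-2-yl)-2,3-dimethoxyphenyl]-6-ethoxy-2-hydroxy-4-(triisopropylsilyloxy)benzaldehyde
Conditions: MgCl2 (3 equiv), Et3N (5 equiv), (CH2O)n (6 equiv), MeCN, reflux; pH 5 phosphate buffer, 0 °C
Reagents that add atoms: paraformaldehyde (as formaldehyde), C=O
Why: Magnesium phenoxide-directed ortho-formylation (Casnati–Skattebøl) delivers formaldehyde only ortho to the free hydroxyl, whose single open ortho carbon is C4a'', and a second formaldehyde oxidises the benzylic alkoxide by hydride transfer.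

Step 6
Reactants: 14 salicylaldehyde of step 5; 15 1-ethynyl-4-methoxybenzene
Product: 16 1-{3-[5-(1,3-dioxolan-2-yl)-2,3-dimethoxyphenyl]-6-ethoxy-2-hydroxy-4-(triisopropylsilyloxy)phenyl}-3-(4-methoxyphenyl)prop-2-yn-1-ol (racemic)
Conditions: 15 (3 equiv), n-BuLi (2.9 equiv), THF, −78 °C; then 14, −78 → 0 °C; sat. aq. NH4Cl
Reagents that add atoms: none
Why: 1,2-Addition of a lithium acetylide to the aldehyde, the first equivalent being spent on the phenol; the carbinol centre is racemic and is removed in step 7.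

Step 7
Reactants: 16 propargylic alcohol of step 6
Product: 17 1-{3-[5-(1,3-dioxolan-2-yl)-2,3-dimethoxyphenyl]-6-ethoxy-2-hydroxy-4-(triisopropylsilyloxy)phenyl}-3-(4-methoxyphenyl)prop-2-yn-1-one
Conditions: activated MnO2 (20 equiv), CH2Cl2, 25 °C
Reagents that add atoms: none
Why: MnO2 oxidises the doubly activated benzylic–propargylic alcohol and leaves the free phenol, acetal and silyl ether alone.

Step 8
Reactants: 17 o-hydroxyaryl ynone
Product: 18 8-[5-(1,3-dioxolan-2-yl)-2,3-dimethoxyphenyl]-5-ethoxy-2-(4-methoxyphenyl)-7-(triisopropylsilyloxy)-4H-chromen-4-one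
Conditions: DMAP (20 mol%), DMF, 40 °C
Reagents that add atoms: none
Why: Nucleophilic catalysis: DMAP adds to the ynone β-carbon and the ortho phenol then closes ring E by 6-endo addition–elimination at C2'', the known DMAP-catalysed cyclisation of o-alkynoylphenols to flavones, which avoids the 5-exo aurone.

Step 9
Reactants: 18 silylated flavone acetal
Product: 20 3-[5-ethoxy-7-hydroxy-2-(4-methoxyphenyl)-4-oxo-4H-chromen-8-yl]-4,5-dimethoxybenzaldehyde, via 7''-hydroxy dioxolane flavone 19 (not isolated)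
Conditions: TBAF (1.1 equiv), THF, 0 °C; then 2 M aq. HCl, 25 °C
Reagents that add atoms: water, O
Why: Fluoride cleaves the aryl silyl ether and aqueous acid hydrolyses the dioxolane, while the alkyl ethers and the flavone are inert to both.

Step 10
Reactants: 20 7''-hydroxy-5''-ethoxy flavone aldehyde
Product: 21 3-[5,7-dihydroxy-2-(4-hydroxyphenyl)-4-oxo-4H-chromen-8-yl]-4,5-dihydroxybenzaldehyde
Conditions: BBr3 (10 equiv), CH2Cl2, −78 → 25 °C; then H2O/THF
Reagents that add atoms: none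
Why: Lewis acid ether cleavage with BBr3 removes the three methyl ethers and the chelated 5''-O-ethyl group in one operation while the molecule is still achiral, and the aldehyde is restored on aqueous work-up.

Step 11
Reactants: 21 pentahydroxy flavone aldehyde
Product: 22 3,4-bis(benzyloxy)-5-{7-(benzyloxy)-2-[4-(benzyloxy)phenyl]-5-hydroxy-4-oxo-4H-chromen-8-yl}benzaldehyde
Conditions: BnBr (4.4 equiv), K2CO3 (5 equiv), DMF, 25 → 40 °C, argon
Reagents that add atoms: benzyl bromide, BrCc1ccccc1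
Why: Williamson etherification of the four free phenols; the 5''-OH, hydrogen-bonded to the C4'' carbonyl, is much less nucleophilic and should stay free under carbonate at this temperature.

Step 12
Reactants: 23 2,4,6-trihydroxyacetophenone
Product: 24 1-[2,4-bis(benzyloxy)-6-hydroxyphenyl]ethan-1-one
Conditions: BnBr (2.05 equiv), K2CO3 (2.2 equiv), DMF, 25 °C
Reagents that add atoms: benzyl bromide, BrCc1ccccc1
Why: Williamson etherification in which one ortho hydroxyl remains chelated to the ketone and is not alkylated.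

Step 13
Reactants: 24 1-[2,4-bis(benzyloxy)-6-hydroxyphenyl]ethan-1-one
Product: 25 tert-butyl 3-[2,4-bis(benzyloxy)-6-hydroxyphenyl]-3-oxopropanoate
Conditions: LiN(SiMe3)2 (3.3 equiv), THF, −78 °C; Boc2O (1.1 equiv), −78 → 0 °C; cold 1 M HCl
Reagents that add atoms: di-tert-butyl dicarbonate, CC(C)(C)OC(=O)OC(=O)OC(C)(C)C
Why: Claisen-type C-acylation of the ketone enolate in the phenoxide–enolate dianion; any O-acylated material should reach the same β-ketoester enolate by Baker–Venkataraman-type O-to-C transfer, and the tert-butyl ester resists lactonisation to the coumarin.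

Step 14
Reactants: 22 tetrabenzyl flavone aldehyde; 25 ring A β-ketoester
Product: 26 tert-butyl 2-[2,4-bis(benzyloxy)-6-hydroxybenzoyl]-3-(3,4-bis(benzyloxy)-5-{7-(benzyloxy)-2-[4-(benzyloxy)phenyl]-5-hydroxy-4-oxo-4H-chromen-8-yl}phenyl)prop-2-enoate (alkene geometry not fixed)
Conditions: piperidine (10 mol%), AcOH (10 mol%), 4 Å molecular sieves, toluene, 25 °C
Reagents that add atoms: none
Why: Knoevenagel condensation of the non-enolisable aryl aldehyde with the active methylene; the ester is the activating group for the ring closure, and the reaction is kept at 25 °C and stopped early to limit uncatalysed cyclisation.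

Step 15
Reactants: 26 alkylidene β-ketoester
Product: 28 (2S)-5,7-bis(benzyloxy)-2-(3,4-bis(benzyloxy)-5-{7-(benzyloxy)-2-[4-(benzyloxy)phenyl]-5-hydroxy-4-oxo-4H-chromen-8-yl}phenyl)-2,3-dihydro-4H-chromen-4-one, via tert-butyl flavanone-3-carboxylate 27 (not isolated)
Conditions: 9-amino-9-deoxy-epi-quinidine 3,5-bis(trifluoromethyl)phenyl thiourea (10 mol%), toluene, −25 °C; then p-TsOH·H2O (0.5 equiv), 80 °C
Reagents that add atoms: none
Why: Bifunctional cinchona thiourea-catalysed intramolecular oxa-Michael addition (6-endo-trig): the thiourea binds the β-ketoester, the quinuclidine activates the phenol and O1 adds to one face of the alkylidene to set C2 as S under catalyst control, after which acid removes the tert-butyl ester by decarboxylation without touching C2.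

Step 16
Reactants: 28 hexabenzyl flavanone–flavone
Product: 29 (2S)-2-{3-[5,7-dihydroxy-2-(4-hydroxyphenyl)-4-oxo-4H-chromen-8-yl]-4,5-dihydroxyphenyl}-5,7-dihydroxy-2,3-dihydro-4H-chromen-4-one (target)
Conditions: H2 (1 atm), 10% Pd/C, THF/MeOH, 25 °C
Reagents that add atoms: none
Why: Hydrogenolysis of the six benzyl ethers under neutral conditions, which should spare both carbonyl groups and the flavone alkene and leave C2 unable to epimerise by base- or acid-induced ring opening.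

## Compound list

1 | 3-bromo-4,5-dimethoxybenzaldehyde | COc1cc(C=O)cc(Br)c1OC | starting material
2 | 2-(3-bromo-4,5-dimethoxyphenyl)-1,3-dioxolane | COc1cc(C2OCCO2)cc(Br)c1OC | intermediate
3 | [5-(1,3-dioxolan-2-yl)-2,3-dimethoxyphenyl]lithium | COc1cc(C2OCCO2)cc([Li])c1OC | intermediate
4 | methyl 5-(1,3-dioxolan-2-yl)-2,3-dimethoxybenzoate | COC(=O)c1cc(C2OCCO2)cc(OC)c1OC | intermediate
5 | lithium enolate of 2,2-dibromo-1-[5-(1,3-dioxolan-2-yl)-2,3-dimethoxyphenyl]ethanone | [Li+].[O-]C(=C(Br)Br)c1cc(C2OCCO2)cc(OC)c1OC | intermediate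
6 | lithium 2-[5-(1,3-dioxolan-2-yl)-2,3-dimethoxyphenyl]ethynolate | [Li+].[O-]C#Cc1cc(C2OCCO2)cc(OC)c1OC | intermediate
7 | {[5-(1,3-dioxolan-2-yl)-2,3-dimethoxyphenyl]ethynyloxy}tri(propan-2-yl)silane | CC(C)[Si](OC#Cc1cc(C2OCCO2)cc(OC)c1OC)(C(C)C)C(C)C | intermediate
8 | 3-ethoxycyclobut-2-en-1-one | CCOC1=CC(=O)C1 | starting material
9 | 3-ethoxybuta-1,3-dien-1-one | CCOC(=C)C=C=O | intermediate
10 | 2-[5-(1,3-dioxolan-2-yl)-2,3-dimethoxyphenyl]-4-(1-ethoxyethenyl)-3-(triisopropylsilyloxy)cyclobut-2-en-1-one (racemic) | CCOC(=C)C1C(=O)C(c2cc(C3OCCO3)cc(OC)c2OC)=C1O[Si](C(C)C)(C(C)C)C(C)C | intermediate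
11 | 2-[5-(1,3-dioxolan-2-yl)-2,3-dimethoxyphenyl]-5-ethoxy-3-(triisopropylsilyloxy)hexa-1,3,5-trien-1-one | CCOC(=C)C=C(O[Si](C(C)C)(C(C)C)C(C)C)C(=C=O)c1cc(C2OCCO2)cc(OC)c1OC | intermediate
12 | 2-[5-(1,3-dioxolan-2-yl)-2,3-dimethoxyphenyl]-5-ethoxy-3-(triisopropylsilyloxy)cyclohexa-2,4-dien-1-one | CCOC1=CC(O[Si](C(C)C)(C(C)C)C(C)C)=C(c2cc(C3OCCO3)cc(OC)c2OC)C(=O)C1 | intermediate
13 | 2-[5-(1,3-dioxolan-2-yl)-2,3-dimethoxyphenyl]-5-ethoxy-3-(triisopropylsilyloxy)phenol | CCOc1cc(O)c(-c2cc(C3OCCO3)cc(OC)c2OC)c(O[Si](C(C)C)(C(C)C)C(C)C)c1 | intermediate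
14 | 3-[5-(1,3-dioxolan-2-yl)-2,3-dimethoxyphenyl]-6-ethoxy-2-hydroxy-4-(triisopropylsilyloxy)benzaldehyde | CCOc1cc(O[Si](C(C)C)(C(C)C)C(C)C)c(-c2cc(C3OCCO3)cc(OC)c2OC)c(O)c1C=O | intermediate
15 | 1-ethynyl-4-methoxybenzene | C#Cc1ccc(OC)cc1 | starting material
16 | 1-{3-[5-(1,3-dioxolan-2-yl)-2,3-dimethoxyphenyl]-6-ethoxy-2-hydroxy-4-(triisopropylsilyloxy)phenyl}-3-(4-methoxyphenyl)prop-2-yn-1-ol (racemic) | CCOc1cc(O[Si](C(C)C)(C(C)C)C(C)C)c(-c2cc(C3OCCO3)cc(OC)c2OC)c(O)c1C(O)C#Cc1ccc(OC)cc1 | intermediate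
17 | 1-{3-[5-(1,3-dioxolan-2-yl)-2,3-dimethoxyphenyl]-6-ethoxy-2-hydroxy-4-(triisopropylsilyloxy)phenyl}-3-(4-methoxyphenyl)prop-2-yn-1-one | CCOc1cc(O[Si](C(C)C)(C(C)C)C(C)C)c(-c2cc(C3OCCO3)cc(OC)c2OC)c(O)c1C(=O)C#Cc1ccc(OC)cc1 | intermediate
18 | 8-[5-(1,3-dioxolan-2-yl)-2,3-dimethoxyphenyl]-5-ethoxy-2-(4-methoxyphenyl)-7-(triisopropylsilyloxy)-4H-chromen-4-one | CCOc1cc(O[Si](C(C)C)(C(C)C)C(C)C)c(-c2cc(C3OCCO3)cc(OC)c2OC)c2oc(-c3ccc(OC)cc3)cc(=O)c12 | intermediate
19 | 8-[5-(1,3-dioxolan-2-yl)-2,3-dimethoxyphenyl]-5-ethoxy-7-hydroxy-2-(4-methoxyphenyl)-4H-chromen-4-one | CCOc1cc(O)c(-c2cc(C3OCCO3)cc(OC)c2OC)c2oc(-c3ccc(OC)cc3)cc(=O)c12 | intermediate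
20 | 3-[5-ethoxy-7-hydroxy-2-(4-methoxyphenyl)-4-oxo-4H-chromen-8-yl]-4,5-dimethoxybenzaldehyde | CCOc1cc(O)c(-c2cc(C=O)cc(OC)c2OC)c2oc(-c3ccc(OC)cc3)cc(=O)c12 | intermediate
21 | 3-[5,7-dihydroxy-2-(4-hydroxyphenyl)-4-oxo-4H-chromen-8-yl]-4,5-dihydroxybenzaldehyde | O=Cc1cc(O)c(O)c(-c2c(O)cc(O)c3c(=O)cc(-c4ccc(O)cc4)oc23)c1 | intermediate
22 | 3,4-bis(benzyloxy)-5-{7-(benzyloxy)-2-[4-(benzyloxy)phenyl]-5-hydroxy-4-oxo-4H-chromen-8-yl}benzaldehyde | O=Cc1cc(OCc2ccccc2)c(OCc2ccccc2)c(-c2c(OCc3ccccc3)cc(O)c3c(=O)cc(-c4ccc(OCc5ccccc5)cc4)oc23)c1 | intermediate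
23 | 2,4,6-trihydroxyacetophenone | CC(=O)c1c(O)cc(O)cc1O | starting material
24 | 1-[2,4-bis(benzyloxy)-6-hydroxyphenyl]ethan-1-one | CC(=O)c1c(O)cc(OCc2ccccc2)cc1OCc1ccccc1 | intermediate
25 | tert-butyl 3-[2,4-bis(benzyloxy)-6-hydroxyphenyl]-3-oxopropanoate | CC(C)(C)OC(=O)CC(=O)c1c(O)cc(OCc2ccccc2)cc1OCc1ccccc1 | intermediate
26 | tert-butyl 2-[2,4-bis(benzyloxy)-6-hydroxybenzoyl]-3-(3,4-bis(benzyloxy)-5-{7-(benzyloxy)-2-[4-(benzyloxy)phenyl]-5-hydroxy-4-oxo-4H-chromen-8-yl}phenyl)prop-2-enoate (alkene geometry not fixed) | CC(C)(C)OC(=O)C(=Cc1cc(OCc2ccccc2)c(OCc2ccccc2)c(-c2c(OCc3ccccc3)cc(O)c3c(=O)cc(-c4ccc(OCc5ccccc5)cc4)oc23)c1)C(=O)c1c(O)cc(OCc2ccccc2)cc1OCc1ccccc1 | intermediate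
27 | tert-butyl (2S)-5,7-bis(benzyloxy)-2-(3,4-bis(benzyloxy)-5-{7-(benzyloxy)-2-[4-(benzyloxy)phenyl]-5-hydroxy-4-oxo-4H-chromen-8-yl}phenyl)-4-oxo-3,4-dihydro-2H-chromene-3-carboxylate (C3 not assigned) | O=C1C(C(=O)OC(C)(C)C)[C@@H](c2cc(OCc3ccccc3)c(OCc3ccccc3)c(-c3c(OCc4ccccc4)cc(O)c4c(=O)cc(-c5ccc(OCc6ccccc6)cc5)oc34)c2)Oc2cc(OCc3ccccc3)cc(OCc3ccccc3)c21 | intermediate
28 | (2S)-5,7-bis(benzyloxy)-2-(3,4-bis(benzyloxy)-5-{7-(benzyloxy)-2-[4-(benzyloxy)phenyl]-5-hydroxy-4-oxo-4H-chromen-8-yl}phenyl)-2,3-dihydro-4H-chromen-4-one | O=C1C[C@@H](c2cc(OCc3ccccc3)c(OCc3ccccc3)c(-c3c(OCc4ccccc4)cc(O)c4c(=O)cc(-c5ccc(OCc6ccccc6)cc5)oc34)c2)Oc2cc(OCc3ccccc3)cc(OCc3ccccc3)c21 | intermediate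
29 | (2S)-2-{3-[5,7-dihydroxy-2-(4-hydroxyphenyl)-4-oxo-4H-chromen-8-yl]-4,5-dihydroxyphenyl}-5,7-dihydroxy-2,3-dihydro-4H-chromen-4-one | O=C1C[C@@H](c2cc(O)c(O)c(-c3c(O)cc(O)c4c(=O)cc(-c5ccc(O)cc5)oc34)c2)Oc2cc(O)cc(O)c21 | target

## Step count and risks

Total step count: 16. Longest linear sequence: 14 steps (steps 1–11, then 14–16, from compound 1); steps 12 and 13 form the ring A branch.

Steps most likely to fail:

**Step 4 (benzannulation).** Oligomerisation of the vinylketene, its capture by the product phenol, or thermal isomerisation of the siloxyalkyne to a silylketene may outrun the [2+2] union. The fallback joins C5'–C8'' by cross-coupling; it sets out from compound 2 and comes back at compound 21. Compound 2 is borylated (B2pin2, PdCl2(dppf), KOAc, dioxane, 90 °C) to 2-[3,4-dimethoxy-5-(4,4,5,5-tetramethyl-1,3,2-dioxaborolan-2-yl)phenyl]-1,3-dioxolane F1. Commercial 5,7-dimethoxy-2-(4-methoxyphenyl)-4H-chromen-4-one is iodinated at C8 (I2, CF3CO2Ag, CH2Cl2) to 8-iodo-5,7-dimethoxy-2-(4-methoxyphenyl)-4H-chromen-4-one F2. Suzuki–Miyaura coupling of F1 and F2 (Pd(PPh3)4, K2CO3, DME/H2O, 85 °C) gives 8-[5-(1,3-dioxolan-2-yl)-2,3-dimethoxyphenyl]-5,7-dimethoxy-2-(4-methoxyphenyl)-4H-chromen-4-one F3. Aqueous HCl in THF releases 3-[5,7-dimethoxy-2-(4-methoxyphenyl)-4-oxo-4H-chromen-8-yl]-4,5-dimethoxybenzaldehyde F4, and BBr3 cleaves its five methyl ethers to give 21.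

**Step 15 (asymmetric oxa-Michael closure).** Uncatalysed or amine-carried background cyclisation, reversible ring opening, or poor facial discrimination with the hindered 6'-benzyloxy aryl ketone may erode the enantiomeric purity. The fallback makes the racemate and resolves it kinetically; it sets out from compounds 22 and 24 and comes back at compound 28. Claisen–Schmidt condensation (KOH, EtOH/THF, 25 °C) gives (E)-1-[2,4-bis(benzyloxy)-6-hydroxyphenyl]-3-(3,4-bis(benzyloxy)-5-{7-(benzyloxy)-2-[4-(benzyloxy)phenyl]-5-hydroxy-4-oxo-4H-chromen-8-yl}phenyl)prop-2-en-1-one F5. NaOAc in refluxing EtOH closes it to racemic 5,7-bis(benzyloxy)-2-(3,4-bis(benzyloxy)-5-{7-(benzyloxy)-2-[4-(benzyloxy)phenyl]-5-hydroxy-4-oxo-4H-chromen-8-yl}phenyl)-2,3-dihydro-4H-chromen-4-one F6. Asymmetric transfer hydrogenation (RuCl(p-cymene)[(R,R)-TsDPEN], HCO2H/Et3N, EtOAc, 25 °C), run past half conversion, should reduce the 2R enantiomer to (2R,4R)-5,7-bis(benzyloxy)-2-(3,4-bis(benzyloxy)-5-{7-(benzyloxy)-2-[4-(benzyloxy)phenyl]-5-hydroxy-4-oxo-4H-chromen-8-yl}phenyl)-3,4-dihydro-2H-chromen-4-ol F7 and leave the 2S ketone 28, which is separated by chromatography.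

**Step 3 (ynolate formation and silylation).** Incomplete carbenoid rearrangement, competing ring lithiation by the excess alkyllithium, or C-silylation of the ynolate may keep the siloxyalkyne from forming cleanly. The fallback reaches the same ynolate by oxidation of an acetylide; it sets out from compound 2 and comes back at compound 7. Sonogashira coupling (Me3SiC≡CH, PdCl2(PPh3)2, CuI, Et3N, 70 °C) gives {[5-(1,3-dioxolan-2-yl)-2,3-dimethoxyphenyl]ethynyl}trimethylsilane F8. K2CO3 in MeOH gives 2-(3-ethynyl-4,5-dimethoxyphenyl)-1,3-dioxolane F9. Deprotonation (LiN(SiMe3)2, THF, −78 °C) and oxidation of the lithium acetylide with t-BuOOLi (from t-BuOOH and LiN(SiMe3)2, −78 → 0 °C) gives ynolate 6, and TIPSOTf then gives 7.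

Further compounds
F1 | step 4 | 2-[3,4-dimethoxy-5-(4,4,5,5-tetramethyl-1,3,2-dioxaborolan-2-yl)phenyl]-1,3-dioxolane | COc1cc(C2OCCO2)cc(B2OC(C)(C)C(C)(C)O2)c1OC
F2 | step 4 | 8-iodo-5,7-dimethoxy-2-(4-methoxyphenyl)-4H-chromen-4-one | COc1ccc(-c2cc(=O)c3c(OC)cc(OC)c(I)c3o2)cc1
F3 | step 4 | 8-[5-(1,3-dioxolan-2-yl)-2,3-dimethoxyphenyl]-5,7-dimethoxy-2-(4-methoxyphenyl)-4H-chromen-4-one | COc1ccc(-c2cc(=O)c3c(OC)cc(OC)c(-c4cc(C5OCCO5)cc(OC)c4OC)c3o2)cc1
F4 | step 4 | 3-[5,7-dimethoxy-2-(4-methoxyphenyl)-4-oxo-4H-chromen-8-yl]-4,5-dimethoxybenzaldehyde | COc1ccc(-c2cc(=O)c3c(OC)cc(OC)c(-c4cc(C=O)cc(OC)c4OC)c3o2)cc1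
F5 | step 15 | (E)-1-[2,4-bis(benzyloxy)-6-hydroxyphenyl]-3-(3,4-bis(benzyloxy)-5-{7-(benzyloxy)-2-[4-(benzyloxy)phenyl]-5-hydroxy-4-oxo-4H-chromen-8-yl}phenyl)prop-2-en-1-one | O=C(/C=C/c1cc(OCc2ccccc2)c(OCc2ccccc2)c(-c2c(OCc3ccccc3)cc(O)c3c(=O)cc(-c4ccc(OCc5ccccc5)cc4)oc23)c1)c1c(O)cc(OCc2ccccc2)cc1OCc1ccccc1
F6 | step 15 | racemic 5,7-bis(benzyloxy)-2-(3,4-bis(benzyloxy)-5-{7-(benzyloxy)-2-[4-(benzyloxy)phenyl]-5-hydroxy-4-oxo-4H-chromen-8-yl}phenyl)-2,3-dihydro-4H-chromen-4-one | O=C1CC(c2cc(OCc3ccccc3)c(OCc3ccccc3)c(-c3c(OCc4ccccc4)cc(O)c4c(=O)cc(-c5ccc(OCc6ccccc6)cc5)oc34)c2)Oc2cc(OCc3ccccc3)cc(OCc3ccccc3)c21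
F7 | step 15 | (2R,4R)-5,7-bis(benzyloxy)-2-(3,4-bis(benzyloxy)-5-{7-(benzyloxy)-2-[4-(benzyloxy)phenyl]-5-hydroxy-4-oxo-4H-chromen-8-yl}phenyl)-3,4-dihydro-2H-chromen-4-ol | O[C@@H]1C[C@H](c2cc(OCc3ccccc3)c(OCc3ccccc3)c(-c3c(OCc4ccccc4)cc(O)c4c(=O)cc(-c5ccc(OCc6ccccc6)cc5)oc34)c2)Oc2cc(OCc3ccccc3)cc(OCc3ccccc3)c21
F8 | step 3 | {[5-(1,3-dioxolan-2-yl)-2,3-dimethoxyphenyl]ethynyl}trimethylsilane | COc1cc(C2OCCO2)cc(C#C[Si](C)(C)C)c1OC
F9 | step 3 | 2-(3-ethynyl-4,5-dimethoxyphenyl)-1,3-dioxolane | COc1cc(C2OCCO2)cc(C#C)c1OC
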